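(The readings were generated by integration for an exercise, and the scatter is random.)

The reagent in the second phase was what I counted in this flask. It stood at 0.800 of the starting material charged, less than one to one, which made it the limiting reagent, and I asked how much of it would appear as target.

| setting | delta | beta | zeta | flask |
|---|---|---|---|---|
| starting material | 0.093 M | 0.093 M | 0.19 M | 0.093 M |
| reagent in the second phase | 0.050 M | 0.11 M | 0.0744 M | 0.0744 M |
| remark | run made earlier | run made earlier | run made earlier |  |
| time |  |  |  | 10 min |
| volume of the second phase over the first |  |  |  | 2.0 |

| run | time / min | target / % |
|---|---|---|
| delta | 1.50 | 12.7 |
| delta | 2.50 | 19.5 |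
| delta | 4.00 | 25.5 |
| delta | 6.00 | 28.2 |
| beta | 1.50 | 26.2 |
| beta | 2.50 | 39.8 |
| beta | 4.00 | 50.1 |
| beta | 6.00 | 53.8 |
| zeta | 1.50 | 12.0 |
| zeta | 2.50 | 17.5 |
| zeta | 4.00 | 21.3 |
| zeta | 6.00 | 22.1 |

(each reading ± 0.3 percentage points)

* when, up to 10 min, the flask holds most target
* the amount of target, in percent of the starting material charged, at that time
* the first time at which target reaches 20%, in the same percent, in min

- in the second phase: reagent in the second phase; everything else is in the first
- charges count per volume of the first phase; a concentration in a rate is the amount of a species over the volume of its own phase; every rate counts per litre of the first phase
- the numbers in the tables scatter by 0.3 percentage points (one standard deviation)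
- what may be going on: reagent in the reaction phase <-> reagent in the second phase; target <-> isomer of the product; starting material + reagent in the reaction phase -> target
- the earlier runs hold the two phases in the same ratio of volumes as the flask asked about

The reagent is charged to the second phase, so it has to cross before it can meet starting material. For the early part I compared the first readings of delta, with 0.538 of reagent per starting material, and beta, with 1.18. At 1.50 min, beta held 2.06 times the target of delta on 2.20 times the reagent, so I reckoned in shares of the reagent charge and joined the two runs in a straight line at this flask's ratio. That put the flask at 18.4% at 1.50 min and 28.2% at 2.50 min, and a straight line between them crossed the asked level at 1.66 min.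

In the middle the rise slowed: from 4.00 min to 6.00 min, delta gained 2.7 percentage points and beta 3.7 points. At the end, delta's last reading stood at 52.5% of its reagent charge. I call this share of the reagent charge standing as target at the highest reading the return. Beta read 45.5%, and zeta, at 0.392, read 56.4%. Joining delta and beta gave this flask a return of 49.6%, hence 39.7% target, and I placed the peak shortly after 6.00 min.

The forecast, holding that “yield scales with reagent”, gave 40.2% at 7 min, with the level reached at 1.66 min. The flask gave 40.2% at 6.50 min, and reached the level at 1.64 min.

    reagent in the reaction phase ⇌ reagent in the second phase, rate k1*([reagent in the reaction phase] - [reagent in the second phase]/K1) per volume of the first phase (partition coefficient = 0.660, kL = 0.00830 s⁻¹)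
    target ⇌ isomer of the product (K = 3.10, k = 0.00190 s⁻¹)
    starting material + reagent in the reaction phase → target (k = 0.320 M⁻¹ s⁻¹)

The flask's return came to 50.2%. I then took the neighbour charged with 0.23 M of starting material, which holds 0.323 of reagent per starting material, less than zeta's 0.392. Carrying the line through delta and zeta out to that ratio gave a return of 58.3%, hence 18.8% target. That neighbour's best was 18.8%. At 10.0 min it held 16.1% target, with 69% of its starting material still there.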